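**Plan**

- Locants: C1 (CH–OAc), C2, C3 (C(OH)CH3), C4=C5, C6, C7 (CH–CH3), C8, C9 (C=O), C10, C11=C12, C13 (CH–O), C14 (CH–iPr), with C15 the lactone carbonyl on C11. In these locants the target is 1S,3S,4E,7S,13R,14R.
- Retrosynthesis: acetate, C3–OH, C9 ketone and isopropyl are traced back to OTBS, OTES, dioxolane and isopropenyl. The C13–C14 bond and the lactone O–C15 bond are then cut together. Further cuts are C4=C5 (cross-metathesis), the bond from C14 to the isopropyl carbon (Wittig) together with C1–O (α-aminoxylation), and C9–C10 (acylation of a furylmethylzinc).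
- Enabling feature: C13 and C14 are adjacent stereocentres, C14 carries a three-carbon branch that can be the γ-end of a 2-methylallyl metal, and the C13 oxygen sits cis to C15 across C11=C12. One aldehyde allylation therefore closes the 14-membered carbocycle, and its alkoxide closes the butenolide.
- Forward: the east piece (C5–C13 and C15, with a 2-silylfuran as masked Z-formyl enoate) comes from 3-furanmethanol and (R)-methyl hydrogen 3-methylglutarate, the west piece (C1–C4, C14) from geraniol. They are joined at C4=C5, the chain is extended to the allylic bromide, the furan is photooxygenated, and both rings then close in one step.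
- Stereochemistry: C7 from the glutarate half-ester; C3 from Sharpless epoxidation of geraniol; C1 from D-proline-catalysed α-aminoxylation; C13 and C14 from the chair transition state of the E-allylchromium, biased by C1; C4=C5 E from cross-metathesis; C11=C12 Z from the furan ring.

Key step: step 23

Assumption: a 2-triethylsilyl group steers the singlet-oxygen oxidation of the furan in the same way as the more common 2-trimethylsilyl group, while surviving the earlier steps better.

Step 1
Reactants: 1 3-furanmethanol
Product: 2 triethyl(furan-3-ylmethoxy)silane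
Conditions: TESCl, imidazole, CH2Cl2, 0 °C → 25 °C
Reagents that add atoms: chlorotriethylsilane, CC[Si](Cl)(CC)CC
Why: Routine silylation of a primary alcohol, which installs the silyl group that is moved onto the ring in the next step.

Step 2
Reactants: 2 triethyl(furan-3-ylmethoxy)silane
Product: 3 [2-(triethylsilyl)furan-3-yl]methanol
Conditions: n-BuLi, HMPA, THF, −78 °C → 25 °C; aq. NH4Cl
Reagents that add atoms: none
Why: n-BuLi lithiates the furan at C2 next to the CH2O group and the silyl group then shifts from oxygen to carbon (1,4 O→C silyl migration, a retro-Brook rearrangement), which puts silicon on the ring carbon that later becomes C15.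

Step 3
Reactants: 3 [2-(triethylsilyl)furan-3-yl]methanol
Product: 4 [3-(chloromethyl)furan-2-yl]triethylsilane
Conditions: PPh3, CCl4, CH2Cl2, 25 °C
Reagents that add atoms: tetrachloromethane, ClC(Cl)(Cl)Cl
Why: Appel chlorination converts the furylmethyl alcohol into the chloride under neutral conditions that should leave the acid-sensitive silylfuran untouched.

Step 4
Reactants: 5 (R)-methyl hydrogen 3-methylglutarate
Product: 6 methyl (3S)-5-chloro-3-methyl-5-oxopentanoate (acid chloride of 5; same spatial arrangement, the descriptor changes only through priorities)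
Conditions: (COCl)2, DMF (cat.), CH2Cl2, 0 °C → 25 °C; used at once
Reagents that add atoms: oxalyl chloride, O=C(Cl)C(=O)Cl
Why: Vilsmeier-type activation turns the free acid end into the acid chloride in the cold, the methyl ester and the β-stereocentre (the later C7, taken unchanged from the half-ester) being unaffected.

Step 5
Reactants: 4 [3-(chloromethyl)furan-2-yl]triethylsilane; 6 methyl (3S)-5-chloro-3-methyl-5-oxopentanoate
Product: 8 methyl (3R)-3-methyl-5-oxo-6-[2-(triethylsilyl)furan-3-yl]hexanoate, via furylmethylzinc chloride 7 (not isolated)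
Conditions: Zn dust, LiCl, THF, 25 °C; then 6, Pd(PPh3)4 (3 mol %), THF, 0 °C → 25 °C
Reagents that add atoms: none
Why: LiCl-assisted zinc insertion into the heterobenzylic chloride gives an ester-tolerant organozinc, and Negishi acylation by the acid chloride forms the C9–C10 bond, the 2-silyl group blocking reaction through the ring carbon.

Step 6
Reactants: 8 methyl (3R)-3-methyl-5-oxo-6-[2-(triethylsilyl)furan-3-yl]hexanoate
Product: 9 methyl (3R)-3-methyl-4-[2-{[2-(triethylsilyl)furan-3-yl]methyl}-1,3-dioxolan-2-yl]butanoate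
Conditions: (Me3SiOCH2)2, Me3SiOTf (5 mol %), CH2Cl2, −78 °C → −20 °C; pyridine
Reagents that add atoms: 1,2-bis(trimethylsilyloxy)ethane, C[Si](C)(C)OCCO[Si](C)(C)C
Why: Aprotic low-temperature ketalisation with the bis-silyl ether of ethylene glycol protects the C9 ketone without protodesilylating the furan, so that C10 is no longer enolisable in the later steps.

Step 7
Reactants: 9 methyl (3R)-3-methyl-4-[2-{[2-(triethylsilyl)furan-3-yl]methyl}-1,3-dioxolan-2-yl]butanoate
Product: 10 (3S)-3-methyl-4-[2-{[2-(triethylsilyl)furan-3-yl]methyl}-1,3-dioxolan-2-yl]butanal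
Conditions: i-Bu2AlH (1.05 equiv), CH2Cl2, −78 °C; MeOH, aq. Rochelle salt
Reagents that add atoms: none
Why: Partial reduction of the methyl ester by i-Bu2AlH stops at the aldehyde because the tetrahedral aluminium hemiacetal is stable at −78 °C, and the dioxolane and silylfuran are inert to the hydride.

Step 8
Reactants: 10 (3S)-3-methyl-4-[2-{[2-(triethylsilyl)furan-3-yl]methyl}-1,3-dioxolan-2-yl]butanal
Product: 11 triethyl[3-({2-[(2S)-2-methylpent-4-en-1-yl]-1,3-dioxolan-2-yl}methyl)furan-2-yl]silane (east fragment)
Conditions: Ph3PCH3Br, KOtBu, THF, 0 °C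
Reagents that add atoms: methyltriphenylphosphonium bromide, C[P+](c1ccccc1)(c1ccccc1)c1ccccc1.[Br-]
Why: Wittig methylenation gives the terminal alkene needed for cross-metathesis, and C7 cannot epimerise because it is not α to the carbonyl.

Step 9
Reactants: 12 geraniol
Product: 13 (2S,3S)-2,3-epoxygeraniol
Conditions: Ti(OiPr)4 (5 mol %), L-(+)-diethyl tartrate (6 mol %), t-BuOOH, 4 Å MS, CH2Cl2, −20 °C
Reagents that add atoms: tert-butyl hydroperoxide, CC(C)(C)OO
Why: Sharpless asymmetric epoxidation, in which the titanium tartrate bound to the allylic hydroxyl delivers oxygen to the face that gives the (2S,3S)-epoxide with L-(+)-tartrate, sets the later C3, and the remote alkene without a directing hydroxyl is left alone.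

Step 10
Reactants: 13 (2S,3S)-2,3-epoxygeraniol
Product: 14 (2R,3S)-2-(iodomethyl)-3-methyl-3-(4-methylpent-3-en-1-yl)oxirane
Conditions: I2, PPh3, imidazole, CH2Cl2, 0 °C
Reagents that add atoms: iodine, II
Why: Appel-type iodination replaces the primary hydroxyl by SN2 at CH2 without opening the epoxide.

Step 11
Reactants: 14 (2R,3S)-2-(iodomethyl)-3-methyl-3-(4-methylpent-3-en-1-yl)oxirane
Product: 15 (S)-linalool
Conditions: Zn dust, AcOH, EtOH, 25 °C
Reagents that add atoms: none
Why: Zinc inserts into the C–I bond and the organozinc opens the neighbouring epoxide by β-elimination (reductive epoxide opening), giving the vinyl carbinol with the C–O bond of the stereocentre untouched and hence retained configuration.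

Step 12
Reactants: 15 (S)-linalool
Product: 17 (4S)-4-methylhex-5-ene-1,4-diol (west fragment), via hydroxy aldehyde 16 (not isolated)
Conditions: O3 (1 equiv), CH2Cl2/MeOH, −78 °C; then NaBH4, −78 °C → 0 °C
Reagents that add atoms: ozone, [O-][O+]=O
Why: Ozonolysis is selective for the electron-rich trisubstituted alkene over the vinyl group next to the carbinol, and borohydride work-up reduces the aldehyde to the primary alcohol.

Step 13
Reactants: 11 triethyl[3-({2-[(2S)-2-methylpent-4-en-1-yl]-1,3-dioxolan-2-yl}methyl)furan-2-yl]silane; 17 (4S)-4-methylhex-5-ene-1,4-diol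
Product: 18 (4S,5E,8S)-4,8-dimethyl-9-[2-{[2-(triethylsilyl)furan-3-yl]methyl}-1,3-dioxolan-2-yl]non-5-ene-1,4-diol
Conditions: second-generation Grubbs catalyst RuCl2(=CHPh)(PCy3)(H2IMes) (5 mol %), 17 (3 equiv), CH2Cl2, 40 °C
Reagents that add atoms: none
Why: In this olefin cross-metathesis the free tertiary allylic alcohol dimerises only slowly, so with 17 in excess the quickly dimerising terminal alkene 11 is funnelled into the cross product, and the quaternary allylic carbon should enforce the E geometry of C4=C5.

Step 14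
Reactants: 18 (4S,5E,8S)-4,8-dimethyl-9-[2-{[2-(triethylsilyl)furan-3-yl]methyl}-1,3-dioxolan-2-yl]non-5-ene-1,4-diol
Product: 19 1,4-bis(triethylsilyl) ether of 18
Conditions: TESOTf (2.5 equiv), 2,6-lutidine, CH2Cl2, −78 °C → 0 °C
Reagents that add atoms: triethylsilyl trifluoromethanesulfonate, CC[Si](CC)(CC)OS(=O)(=O)C(F)(F)F
Why: The silyl triflate with a hindered base silylates the primary and also the hindered tertiary hydroxyl, the short cold exposure sparing the ketone dioxolane.

Step 15
Reactants: 19 1,4-bis(triethylsilyl) ether of 18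
Product: 20 (4S,5E,8S)-4,8-dimethyl-4-(triethylsilyloxy)-9-[2-{[2-(triethylsilyl)furan-3-yl]methyl}-1,3-dioxolan-2-yl]non-5-enal
Conditions: (COCl)2, DMSO, CH2Cl2, −78 °C → −30 °C; then Et3N, → 0 °C
Reagents that add atoms: none
Why: Under Swern conditions a primary triethylsilyl ether is cleaved by the chlorosulfonium salt and oxidised in the same pot while the tertiary triethylsilyl ether is inert, so the C14 aldehyde should arise without a separate deprotection.

Step 16
Reactants: 20 (4S,5E,8S)-4,8-dimethyl-4-(triethylsilyloxy)-9-[2-{[2-(triethylsilyl)furan-3-yl]methyl}-1,3-dioxolan-2-yl]non-5-enal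
Product: 22 ethyl (2E,4S,6S,7E,10S)-4-(anilinooxy)-2,6,10-trimethyl-6-(triethylsilyloxy)-11-[2-{[2-(triethylsilyl)furan-3-yl]methyl}-1,3-dioxolan-2-yl]undeca-2,7-dienoate, via alpha-anilinooxy aldehyde 21 (not isolated)
Conditions: PhNO, D-proline (20 mol %), CHCl3, 0 °C; then Ph3P=C(CH3)CO2Et, 0 °C → 25 °C
Reagents that add atoms: nitrosobenzene, O=Nc1ccccc1; ethyl 2-(triphenylphosphoranylidene)propanoate, CCOC(=O)C(C)=P(c1ccccc1)(c1ccccc1)c1ccccc1
Why: In this enamine-catalysed α-aminoxylation the D-proline enamine attacks nitrosobenzene at oxygen through the hydrogen-bonded transition state and sets C1 as S under catalyst control (L-proline gives R), and the labile α-oxy aldehyde is trapped at once by Wittig olefination with the stabilised ylide, which gives the E-trisubstituted enoate.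

Step 17
Reactants: 22 ethyl (2E,4S,6S,7E,10S)-4-(anilinooxy)-2,6,10-trimethyl-6-(triethylsilyloxy)-11-[2-{[2-(triethylsilyl)furan-3-yl]methyl}-1,3-dioxolan-2-yl]undeca-2,7-dienoate
Product: 23 the corresponding 4-hydroxy ester (C1–OH free)
Conditions: Cu(OAc)2 (30 mol %), EtOH, 25 °C
Reagents that add atoms: none
Why: Copper-catalysed N–O cleavage of the O-alkyl-N-phenylhydroxylamine frees the C1 alcohol under neutral conditions that leave the enoate, silyl ethers and dioxolane intact.

Step 18
Reactants: 23 ethyl (2E,4S,6S,7E,10S)-4-hydroxy-2,6,10-trimethyl-6-(triethylsilyloxy)-11-[2-{[2-(triethylsilyl)furan-3-yl]methyl}-1,3-dioxolan-2-yl]undeca-2,7-dienoate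
Product: 24 the corresponding 4-(tert-butyldimethylsilyl) ether (C1–OTBS)
Conditions: TBSOTf, 2,6-lutidine, CH2Cl2, −78 °C
Reagents that add atoms: tert-butyldimethylsilyl trifluoromethanesulfonate, CC(C)(C)[Si](C)(C)OS(=O)(=O)C(F)(F)F
Why: Silylation of the secondary allylic alcohol gives the robust, poorly leaving C1 substituent that the ring closure needs.

Step 19
Reactants: 24 ethyl (2E,4S,6S,7E,10S)-4-(tert-butyldimethylsilyloxy)-2,6,10-trimethyl-6-(triethylsilyloxy)-11-[2-{[2-(triethylsilyl)furan-3-yl]methyl}-1,3-dioxolan-2-yl]undeca-2,7-dienoate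
Product: 25 (2E,4S,6S,7E,10S)-4-(tert-butyldimethylsilyloxy)-2,6,10-trimethyl-6-(triethylsilyloxy)-11-[2-{[2-(triethylsilyl)furan-3-yl]methyl}-1,3-dioxolan-2-yl]undeca-2,7-dien-1-ol
Conditions: i-Bu2AlH (2.5 equiv), CH2Cl2, −78 °C; aq. Rochelle salt
Reagents that add atoms: none
Why: 1,2-Reduction of the enoate by i-Bu2AlH gives the primary allylic alcohol with the double-bond geometry unchanged.

Step 20
Reactants: 25 (2E,4S,6S,7E,10S)-4-(tert-butyldimethylsilyloxy)-2,6,10-trimethyl-6-(triethylsilyloxy)-11-[2-{[2-(triethylsilyl)furan-3-yl]methyl}-1,3-dioxolan-2-yl]undeca-2,7-dien-1-ol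
Product: 26 the corresponding primary allylic bromide (CH2OH → CH2Br)
Conditions: CBr4, PPh3, 2,6-lutidine, CH2Cl2, 0 °C
Reagents that add atoms: tetrabromomethane, BrC(Br)(Br)Br
Why: Appel bromination of the primary allylic alcohol under buffered conditions is done here because no aldehyde or electron-poor alkene is yet present to react with the phosphine.

Step 21
Reactants: 26 seco allylic bromide carrying the 2-triethylsilylfuran (C1 OTBS, C3 OTES, C9 dioxolane)
Product: 29 hydroxybutenolide bromide [3-substituted 5-hydroxy-2(5H)-furanone in place of the furan; other groups as in 26; lactol carbon as an epimer mixture], via furan endoperoxide 27 (not isolated), via triethylsilyl Z-formyl enoate 28 (not isolated)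
Conditions: O2, hν (visible), tetraphenylporphyrin (cat.), CH2Cl2, −78 °C; then H2O/THF, 0 °C
Reagents that add atoms: dioxygen, O=O
Why: Singlet oxygen adds [4+2] to the furan much faster than it undergoes ene reaction with the oxygen-flanked trisubstituted alkene, and the 1,2-shift of silicon to the peroxide oxygen turns the silyl-bearing carbon into the carboxyl carbon C15 and the other α-carbon into the C13 aldehyde, the ring keeping C11=C12 Z.

Step 22
Reactants: 29 hydroxybutenolide bromide
Product: 30 seco allylic bromide Z-formyl enoate methyl ester (C1 OTBS, C3 OTES, C9 dioxolane)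
Conditions: CH2N2, Et2O, 0 °C, short contact; N2 purge
Reagents that add atoms: diazomethane, C=[N+]=[N-]
Why: Diazomethane esterifies only the open-chain carboxylic acid tautomer of the pseudo-acid, which drains the ring–chain equilibrium into the methyl Z-4-oxo-2-enoate with the double-bond geometry retained.

Step 23
Reactants: 30 seco allylic bromide Z-formyl enoate methyl ester
Product: 32 14-isopropenyl bicyclic butenolide (C1 OTBS, C3 OTES, C9 dioxolane; 1S,3S,4E,7S,13R,14S), via macrocyclic C13 hydroxy methyl ester 31 (not isolated)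
Conditions: CrCl2 (10 equiv), 4 Å MS, THF, 25 °C, slow addition of 30 (final 1 mM); aq. NH4Cl
Reagents that add atoms: none
Why: Two equivalents of CrCl2 (divalent chromium) reduce the allylic bromide to an allylchromium dichloride (trivalent chromium) that settles into the isomer with CH2Cr trans to C1 and adds through its γ-carbon C14 to the C13 aldehyde in a closed six-membered chair transition state, the closest known reaction type being the intramolecular Nozaki–Hiyama allylation used to close 14-membered carbocycles. The carbocycle closes by this intramolecular carbonyl addition, favoured over chain growth by slow addition into high dilution, and the butenolide then closes by 5-exo-trig acyl substitution of the C13 chromium alkoxide on the C15 methyl ester, which the Z geometry of C11=C12 holds next to it. C13 and C14 are set together: with the C1-bearing substituent and the aldehyde residue both equatorial in the chair, the C13 oxygen and the C1 branch on C14 come out anti, as the target requires. The absolute sense at C14 is governed by C1, because allylic 1,3-strain with the methyl group on the central allyl carbon keeps the C1–H bond in the allyl plane and the aldehyde then approaches the face opposite the bulky C1 silyloxy group. The step also needs attack on the aldehyde only and at the γ- rather than the α-carbon, both normal for substituted allylchromium reagents, which leave ester, dioxolane and silyl ethers alone. The silyl ether at C1, a poor leaving group, is there to suppress 1,4-elimination of the allylmetal to a diene.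

Step 24
Reactants: 32 14-isopropenyl bicyclic butenolide
Product: 33 14-isopropyl bicyclic butenolide (C1 OTBS, C3 OTES, C9 dioxolane)
Conditions: H2 (1 atm), RhCl(PPh3)3 (10 mol %), benzene/EtOH, 25 °C
Reagents that add atoms: none
Why: Homogeneous hydrogenation with RhCl(PPh3)3 discriminates by substitution, reducing the 1,1-disubstituted isopropenyl group while the E-disubstituted C4=C5 next to quaternary C3 and the trisubstituted conjugated C11=C12 should remain, and no stereocentre is formed.

Step 25
Reactants: 33 14-isopropyl bicyclic butenolide (C1 OTBS, C3 OTES, C9 dioxolane)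
Product: 34 C1,C3-diol with C9 dioxolane (1S,3S,4E,7S,13R,14R)
Conditions: HF·pyridine, pyridine, THF, 0 °C → 25 °C
Reagents that add atoms: none
Why: Buffered fluoride cleaves both Si–O bonds while the dioxolane, the butenolide and the tertiary allylic alcohol are stable to the weakly acidic medium.

Step 26
Reactants: 34 C1,C3-diol with C9 dioxolane
Product: 35 C1 acetate with free C3 hydroxyl and C9 dioxolane
Conditions: Ac2O, pyridine, DMAP (cat.), CH2Cl2, 0 °C → 25 °C
Reagents that add atoms: acetic anhydride, CC(=O)OC(C)=O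
Why: Nucleophile-catalysed acylation takes the secondary C1 hydroxyl and leaves the tertiary C3 hydroxyl, and it is run while C9 is still masked so that the base cannot move C11=C12 into conjugation with a ketone.

Step 27
Reactants: 35 C1 acetate with free C3 hydroxyl and C9 dioxolane
Product: 36 target (CNP0200490.2)
Conditions: PPTS, acetone/H2O, 40 °C
Reagents that add atoms: water, O
Why: Mild acid-catalysed hydrolysis (transketalisation into acetone) releases the C9 ketone under conditions weak enough not to ionise the tertiary allylic alcohol or cleave the acetate.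

**Compound list**

1 | 3-furanmethanol | OCc1ccoc1 | starting material
2 | triethyl(furan-3-ylmethoxy)silane | CC[Si](CC)(CC)OCc1ccoc1 | intermediate
3 | [2-(triethylsilyl)furan-3-yl]methanol | OCc1ccoc1[Si](CC)(CC)CC | intermediate
4 | [3-(chloromethyl)furan-2-yl]triethylsilane | ClCc1ccoc1[Si](CC)(CC)CC | intermediate
5 | (R)-methyl hydrogen 3-methylglutarate | COC(=O)C[C@H](C)CC(=O)O | starting material
6 | methyl (3S)-5-chloro-3-methyl-5-oxopentanoate | COC(=O)C[C@H](C)CC(Cl)=O | intermediate
7 | {[2-(triethylsilyl)furan-3-yl]methyl}zinc chloride | Cl[Zn]Cc1ccoc1[Si](CC)(CC)CC | intermediate (not isolated)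
8 | methyl (3R)-3-methyl-5-oxo-6-[2-(triethylsilyl)furan-3-yl]hexanoate | COC(=O)C[C@H](C)CC(=O)Cc1ccoc1[Si](CC)(CC)CC | intermediate
9 | methyl (3R)-3-methyl-4-[2-{[2-(triethylsilyl)furan-3-yl]methyl}-1,3-dioxolan-2-yl]butanoate | COC(=O)C[C@H](C)CC1(OCCO1)Cc2ccoc2[Si](CC)(CC)CC | intermediate
10 | (3S)-3-methyl-4-[2-{[2-(triethylsilyl)furan-3-yl]methyl}-1,3-dioxolan-2-yl]butanal | O=CC[C@H](C)CC1(OCCO1)Cc2ccoc2[Si](CC)(CC)CC | intermediate
11 | triethyl[3-({2-[(2S)-2-methylpent-4-en-1-yl]-1,3-dioxolan-2-yl}methyl)furan-2-yl]silane | C=CC[C@H](C)CC1(OCCO1)Cc2ccoc2[Si](CC)(CC)CC | intermediate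
12 | geraniol | CC(C)=CCC/C(C)=C/CO | starting material
13 | (2S,3S)-2,3-epoxygeraniol | OC[C@@H]1O[C@@]1(C)CCC=C(C)C | intermediate
14 | (2R,3S)-2-(iodomethyl)-3-methyl-3-(4-methylpent-3-en-1-yl)oxirane | IC[C@@H]1O[C@@]1(C)CCC=C(C)C | intermediate
15 | (S)-linalool | C=C[C@@](C)(O)CCC=C(C)C | intermediate
16 | (4S)-4-hydroxy-4-methylhex-5-enal | C=C[C@@](C)(O)CCC=O | intermediate (not isolated)
17 | (4S)-4-methylhex-5-ene-1,4-diol | C=C[C@@](C)(O)CCCO | intermediate
18 | (4S,5E,8S)-4,8-dimethyl-9-[2-{[2-(triethylsilyl)furan-3-yl]methyl}-1,3-dioxolan-2-yl]non-5-ene-1,4-diol | OCCC[C@](C)(O)/C=C/C[C@H](C)CC1(OCCO1)Cc2ccoc2[Si](CC)(CC)CC | intermediate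
19 | 1,4-bis(triethylsilyl) ether of 18 | CC[Si](CC)(CC)OCCC[C@](C)(O[Si](CC)(CC)CC)/C=C/C[C@H](C)CC1(OCCO1)Cc2ccoc2[Si](CC)(CC)CC | intermediate
20 | (4S,5E,8S)-4,8-dimethyl-4-(triethylsilyloxy)-9-[2-{[2-(triethylsilyl)furan-3-yl]methyl}-1,3-dioxolan-2-yl]non-5-enal | O=CCC[C@](C)(O[Si](CC)(CC)CC)/C=C/C[C@H](C)CC1(OCCO1)Cc2ccoc2[Si](CC)(CC)CC | intermediate
21 | (2S)-2-(anilinooxy) derivative of 20 | O=C[C@@H](ONc1ccccc1)C[C@](C)(O[Si](CC)(CC)CC)/C=C/C[C@H](C)CC1(OCCO1)Cc2ccoc2[Si](CC)(CC)CC | intermediate (not isolated)
22 | ethyl (2E,4S,6S,7E,10S)-4-(anilinooxy)-2,6,10-trimethyl-6-(triethylsilyloxy)-11-[2-{[2-(triethylsilyl)furan-3-yl]methyl}-1,3-dioxolan-2-yl]undeca-2,7-dienoate | CCOC(=O)/C(C)=C/[C@@H](ONc1ccccc1)C[C@](C)(O[Si](CC)(CC)CC)/C=C/C[C@H](C)CC1(OCCO1)Cc2ccoc2[Si](CC)(CC)CC | intermediate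
23 | 4-hydroxy ester corresponding to 22 (C1–OH) | CCOC(=O)/C(C)=C/[C@@H](O)C[C@](C)(O[Si](CC)(CC)CC)/C=C/C[C@H](C)CC1(OCCO1)Cc2ccoc2[Si](CC)(CC)CC | intermediate
24 | 4-(tert-butyldimethylsilyloxy) ester (C1–OTBS) | CCOC(=O)/C(C)=C/[C@@H](O[Si](C)(C)C(C)(C)C)C[C@](C)(O[Si](CC)(CC)CC)/C=C/C[C@H](C)CC1(OCCO1)Cc2ccoc2[Si](CC)(CC)CC | intermediate
25 | (2E,4S,6S,7E,10S)-4-(tert-butyldimethylsilyloxy)-2,6,10-trimethyl-6-(triethylsilyloxy)-11-[2-{[2-(triethylsilyl)furan-3-yl]methyl}-1,3-dioxolan-2-yl]undeca-2,7-dien-1-ol | OC/C(C)=C/[C@@H](O[Si](C)(C)C(C)(C)C)C[C@](C)(O[Si](CC)(CC)CC)/C=C/C[C@H](C)CC1(OCCO1)Cc2ccoc2[Si](CC)(CC)CC | intermediate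
26 | primary allylic bromide corresponding to 25 | BrC/C(C)=C/[C@@H](O[Si](C)(C)C(C)(C)C)C[C@](C)(O[Si](CC)(CC)CC)/C=C/C[C@H](C)CC1(OCCO1)Cc2ccoc2[Si](CC)(CC)CC | intermediate
27 | 2,5-endoperoxide of the silylfuran in 26 | BrC/C(C)=C/[C@@H](O[Si](C)(C)C(C)(C)C)C[C@](C)(O[Si](CC)(CC)CC)/C=C/C[C@H](C)CC1(OCCO1)CC2=CC3OOC2([Si](CC)(CC)CC)O3 | intermediate (not isolated)
28 | triethylsilyl ester of the Z-formyl enoic acid | BrC/C(C)=C/[C@@H](O[Si](C)(C)C(C)(C)C)C[C@](C)(O[Si](CC)(CC)CC)/C=C/C[C@H](C)CC1(OCCO1)C/C(C(=O)O[Si](CC)(CC)CC)=C/C=O | intermediate (not isolated)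
29 | hydroxybutenolide bromide (5-hydroxy-2(5H)-furanone, lactol epimers) | BrC/C(C)=C/[C@@H](O[Si](C)(C)C(C)(C)C)C[C@](C)(O[Si](CC)(CC)CC)/C=C/C[C@H](C)CC1(OCCO1)CC2=CC(O)OC2=O | intermediate
30 | seco allylic bromide Z-formyl enoate methyl ester (C1 OTBS, C3 OTES, C9 dioxolane) | BrC/C(C)=C/[C@@H](O[Si](C)(C)C(C)(C)C)C[C@](C)(O[Si](CC)(CC)CC)/C=C/C[C@H](C)CC1(OCCO1)C/C(C(=O)OC)=C/C=O | intermediate
31 | macrocyclic C13 hydroxy methyl ester with C14 isopropenyl | CC(C)(C)[Si](C)(C)O[C@H]1C[C@](C)(O[Si](CC)(CC)CC)/C=C/C[C@H](C)CC3(OCCO3)C/C(C(=O)OC)=C/[C@@H](O)[C@@H]1C(C)=C | intermediate (not isolated)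
32 | 14-isopropenyl bicyclic butenolide (C1 OTBS, C3 OTES, C9 dioxolane) | CC(C)(C)[Si](C)(C)O[C@H]1C[C@](C)(O[Si](CC)(CC)CC)/C=C/C[C@H](C)CC3(OCCO3)CC2=C[C@@H](OC2=O)[C@@H]1C(C)=C | intermediate
33 | 14-isopropyl bicyclic butenolide (C1 OTBS, C3 OTES, C9 dioxolane) | CC(C)(C)[Si](C)(C)O[C@H]1C[C@](C)(O[Si](CC)(CC)CC)/C=C/C[C@H](C)CC3(OCCO3)CC2=C[C@@H](OC2=O)[C@@H]1C(C)C | intermediate
34 | C1,C3-diol with C9 dioxolane | O[C@H]1C[C@](C)(O)/C=C/C[C@H](C)CC3(OCCO3)CC2=C[C@@H](OC2=O)[C@@H]1C(C)C | intermediate
35 | C1 acetate with C3 hydroxyl and C9 dioxolane | CC(=O)O[C@H]1C[C@](C)(O)/C=C/C[C@H](C)CC3(OCCO3)CC2=C[C@@H](OC2=O)[C@@H]1C(C)C | intermediate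
36 | CNP0200490.2 | CC(=O)O[C@H]1C[C@](C)(O)/C=C/C[C@H](C)CC(=O)CC2=C[C@@H](OC2=O)[C@@H]1C(C)C | target

**Step count and risks**

Total: 27 steps. Longest linear sequence: 22 steps (steps 1–3, 5–8 and 13–27).

Step 23 is the most likely to fail. Chain growth between molecules can outrun ring closure, the excess low-valent chromium can reduce the electron-poor C11=C12 bond by electron transfer, and the facial bias from C1 may be eroded in the macrocyclic transition state. The fallback sets out from 29 and returns at 32. Compound 29 is not methylated but stirred at high dilution with indium powder in THF/aqueous NH4Cl. The allylindium species adds in Barbier fashion to the open-chain aldehyde tautomer of the pseudo-acid, a reaction known for γ-hydroxybutenolides, and gives the macrocyclic C13 hydroxy acid F1 as its indium salt. Acidification to about pH 3 should lactonise it to 32. This avoids both the reducing chromium salt and the labile aldehyde ester.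

Step 22 is the second risk. Diazomethane can add as a 1,3-dipole across the doubly activated C11=C12 bond, and the Z-formyl enoate can isomerise to the E form, which cannot lactonise. The fallback sets out from 26 and returns at 32. The photooxygenation of step 21 is run without the aqueous hydrolysis, the cold solution is exchanged into dry THF, and the triethylsilyl Z-formyl enoate 28 is added slowly to CrCl2 as in step 23. Allylation should give the macrocyclic C13 hydroxy triethylsilyl ester F2 as its chromium alkoxide, which lactonises in the flask or on mild acidic work-up with loss of the silanol to give 32. No diazomethane and no isolated formyl ester are then needed.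

Step 27 is the third risk. Acid can ionise the tertiary allylic C3 alcohol, leading to allylic transposition or elimination, and can move C11=C12 into conjugation with the freed C9 ketone. The fallback sets out from 33 and returns at 36. The dioxolane is hydrolysed first (PPTS, wet acetone) while C3 is still a silyl ether and cannot ionise as easily, giving the C9 ketone bis-silyl ether F3. Buffered HF·pyridine then gives the keto diol F4. Acetylation with Ac2O in pyridine at 0 °C without DMAP completes 36, the last step then being run under the least enolising conditions available.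

**Further compounds**

F1 | step 23 | macrocyclic C13 hydroxy acid (C14 isopropenyl, C1 OTBS, C3 OTES, C9 dioxolane) | CC(C)(C)[Si](C)(C)O[C@H]1C[C@](C)(O[Si](CC)(CC)CC)/C=C/C[C@H](C)CC3(OCCO3)C/C(C(=O)O)=C/[C@@H](O)[C@@H]1C(C)=C
F2 | step 22 | macrocyclic C13 hydroxy triethylsilyl ester (C14 isopropenyl, C1 OTBS, C3 OTES, C9 dioxolane) | CC(C)(C)[Si](C)(C)O[C@H]1C[C@](C)(O[Si](CC)(CC)CC)/C=C/C[C@H](C)CC3(OCCO3)C/C(C(=O)O[Si](CC)(CC)CC)=C/[C@@H](O)[C@@H]1C(C)=C
F3 | step 27 | C9 ketone bis-silyl ether (C1 OTBS, C3 OTES, C14 isopropyl) | CC(C)(C)[Si](C)(C)O[C@H]1C[C@](C)(O[Si](CC)(CC)CC)/C=C/C[C@H](C)CC(=O)CC2=C[C@@H](OC2=O)[C@@H]1C(C)C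
F4 | step 27 | keto diol (deacetyl target) | O[C@H]1C[C@](C)(O)/C=C/C[C@H](C)CC(=O)CC2=C[C@@H](OC2=O)[C@@H]1C(C)C
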